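**Retrosynthetic overview**
- Target 11 ⇐ aryl alkyne 7 + 4-iodoresorcinol 10 by domino Sonogashira / 5-endo-dig annulation (benzofuran ring formed last).
- 7 ⇐ aldehyde 5 by one-carbon homologation; 10 ⇐ resorcinol 8 by mono-iodination.
- 5 ⇐ unsymmetrical bis-ether 4 by a one-pot double aromatic Claisen cascade. The reverse-prenyl ether gives the C-prenyl phenol and the propargyl ether gives the 2,2-dimethylpyran ring, each through a dearomatised cyclohexadienone.
- 4 ⇐ C2v-symmetric bis(1,1-dimethylpropargyl) ether 3 by desymmetrising mono-semihydrogenation; 3 ⇐ 3,5-dihydroxybenzaldehyde 1 + 3-chloro-3-methylbut-1-yne 2.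
- Ring order: pyran ring (step 3), then benzofuran (step 6).

Assumption: the target has no stereocentre and no hindered stereogenic axis, so it is achiral and "single enantiomer" needs no stereocontrol; the route delivers the single constitutional isomer drawn.

**Step 1**
Reactants: 1, 3,5-dihydroxybenzaldehyde; 2, 3-chloro-3-methylbut-1-yne
Product: 3, 3,5-bis[(2-methylbut-3-yn-2-yl)oxy]benzaldehyde
Conditions: 2 (2.6 equiv), DBU (3 equiv), CuCl2·2H2O (1 mol %), MeCN, 0 °C → rt
Reagents that add atoms: 3-chloro-3-methylbut-1-yne, CC(C)(Cl)C#C
Why: Cu-catalysed propargylic O-alkylation of phenols (via a Cu-acetylide/allenylidene species) gives tertiary aryl propargyl ethers; both equivalent OH groups react and the aldehyde is inert.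

**Step 2**
Reactants: 3, 3,5-bis[(2-methylbut-3-yn-2-yl)oxy]benzaldehyde
Product: 4, 3-[(2-methylbut-3-en-2-yl)oxy]-5-[(2-methylbut-3-yn-2-yl)oxy]benzaldehyde
Conditions: H2 (1.0 equiv, gas burette), Lindlar cat., quinoline, EtOAc, rt; filter through Celite and carry the crude forward
Reagents that add atoms: none
Why: Lindlar semihydrogenation stops at the alkene, and the two remote alkynes react independently, so 1 equiv H2 gives roughly 1:2:1 of 3 : 4 : bis-alkene. This is the symmetry-breaking step; the mixture is not separated here because the three step-3 products differ in the number of free OH groups (0, 1, 2).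

**Step 3**
Reactants: 4, 3-[(2-methylbut-3-en-2-yl)oxy]-5-[(2-methylbut-3-yn-2-yl)oxy]benzaldehyde
Product: 5, 7-hydroxy-2,2-dimethyl-6-(3-methylbut-2-en-1-yl)-2H-chromene-5-carbaldehyde
Conditions: PhNEt2 (0.05 M), Ar, 120 °C, 1 h, then 180 °C, 3 h; chromatography (5 is the mono-phenol fraction)
Reagents that add atoms: none
Why: Tandem aromatic Claisen rearrangements. The 1,1-dimethylallyl ether undergoes [3,3] shift and re-aromatisation to the o-prenyl phenol, and the propargyl ether undergoes [3,3] shift, enolisation, 1,5-H shift and oxa-6π electrocyclisation to the 2,2-dimethyl-2H-chromene. Both shifts are predicted to go to C2/C6, which are ortho to the meta-acceptor CHO and para to the other oxygen (matched directing effects), not to C4 between the oxygens. The one-pot combination at these hindered positions is a prediction, not an established result.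

**Step 4**
Reactants: 5, 7-hydroxy-2,2-dimethyl-6-(3-methylbut-2-en-1-yl)-2H-chromene-5-carbaldehyde; 6, dimethyl (1-diazo-2-oxopropyl)phosphonate (Ohira–Bestmann reagent)
Product: 7, 5-ethynyl-2,2-dimethyl-6-(3-methylbut-2-en-1-yl)-2H-chromen-7-ol
Conditions: 6 (2 equiv), K2CO3 (3.5 equiv), MeOH, 0 °C → rt, 24 h
Reagents that add atoms: dimethyl (1-diazo-2-oxopropyl)phosphonate, COP(=O)(OC)C(=[N+]=[N-])C(C)=O (supplies the terminal alkyne carbon)
Why: Seyferth–Gilbert homologation (Ohira–Bestmann variant): the diazomethylphosphonate anion adds to the aldehyde, and HWE-type elimination, N2 loss and 1,2-H shift give the terminal alkyne. The mild carbonate/methanol conditions tolerate the phenol (as phenoxide), the prenyl group and the chromene.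

**Step 5**
Reactants: 8, resorcinol; 9, iodine monochloride
Product: 10, 4-iodobenzene-1,3-diol (4-iodoresorcinol)
Conditions: ICl (1.0 equiv), Et2O, 0 °C → rt
Reagents that add atoms: iodine monochloride, ClI
Why: Electrophilic aromatic iodination; ICl in ether iodinates C4 (para to one OH, ortho to the other) and one equivalent limits di-iodination.

**Step 6**
Reactants: 7, 5-ethynyl-2,2-dimethyl-6-(3-methylbut-2-en-1-yl)-2H-chromen-7-ol; 10, 4-iodobenzene-1,3-diol
Product: 11, cathafuran C, 5-(6-hydroxy-1-benzofuran-2-yl)-2,2-dimethyl-6-(3-methylbut-2-en-1-yl)-2H-chromen-7-ol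
Conditions: PdCl2(PPh3)2 (5 mol %), CuI (10 mol %), Et3N, DMF (degassed), rt → 80 °C
Reagents that add atoms: none (all product atoms come from 7 and 10)
Why: Domino Sonogashira coupling / 5-endo-dig hydroalkoxylation (Cacchi-type benzofuran annulation). The OH ortho to iodine closes onto the alkyne and the para OH becomes the benzofuran 6-OH. The phenol on 7 is meta to the alkyne and cannot cyclise, and the non-acidic conditions preserve the o-prenylphenol and chromene.

**Compound list**
1 | 3,5-dihydroxybenzaldehyde | O=Cc1cc(O)cc(O)c1 | starting material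
2 | 3-chloro-3-methylbut-1-yne | CC(C)(Cl)C#C | starting material
3 | 3,5-bis[(2-methylbut-3-yn-2-yl)oxy]benzaldehyde | O=Cc1cc(OC(C)(C)C#C)cc(OC(C)(C)C#C)c1 | intermediate
4 | 3-[(2-methylbut-3-en-2-yl)oxy]-5-[(2-methylbut-3-yn-2-yl)oxy]benzaldehyde | O=Cc1cc(OC(C)(C)C=C)cc(OC(C)(C)C#C)c1 | intermediate
5 | 7-hydroxy-2,2-dimethyl-6-(3-methylbut-2-en-1-yl)-2H-chromene-5-carbaldehyde | CC(C)=CCc1c(O)cc2c(c1C=O)C=CC(C)(C)O2 | intermediate
6 | dimethyl (1-diazo-2-oxopropyl)phosphonate | COP(=O)(OC)C(=[N+]=[N-])C(C)=O | starting material
7 | 5-ethynyl-2,2-dimethyl-6-(3-methylbut-2-en-1-yl)-2H-chromen-7-ol | CC(C)=CCc1c(O)cc2c(c1C#C)C=CC(C)(C)O2 | intermediate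
8 | resorcinol | Oc1cccc(O)c1 | starting material
9 | iodine monochloride | ClI | starting material
10 | 4-iodobenzene-1,3-diol | Oc1ccc(I)c(O)c1 | intermediate
11 | cathafuran C (achiral) | CC(C)=CCc1c(O)cc2c(c1-c1cc3ccc(O)cc3o1)C=CC(C)(C)O2 | target

**Totals**
Total steps: 6. Longest linear sequence: 5 (steps 1, 2, 3, 4, 6); step 5 is a one-step side branch.

**Three steps most likely to fail, with fallbacks**
1. Step 3 (regiochemistry and efficiency of the double Claisen cascade; a thermal carbonyl-ene reaction between CHO and the prenyl group is a possible side path). Fallback: give up the propargyl-Claisen pyran formation. Fully semihydrogenate 3 to the bis(1,1-dimethylallyl) ether and run a double Claisen to symmetric 3,5-dihydroxy-2,6-diprenylbenzaldehyde. Then desymmetrise by mono-oxidative cyclisation of one prenyl/OH pair with DDQ (1 equiv) to reach 5.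
2. Step 2 (statistical mono-reduction, possible over-reduction, 50 % ceiling). Fallback: replace desymmetrisation by partial reduction with stepwise unsymmetrical etherification. Mono-propargylate 1 with 2 (1 equiv), then O-reverse-prenylate the remaining phenol by Pd(0)-catalysed allylic substitution with tert-butyl 2-methylbut-3-en-2-yl carbonate, giving 4 directly.
3. Step 6 (one-pot coupling/annulation with three free phenols and an electron-rich aryl iodide; Glaser dimerisation of 7). Fallback: change the benzofuran disconnection. Carry out a Wittig olefination of aldehyde 5 with a (2-hydroxy-4-silyloxybenzyl)triphenylphosphonium salt to the 2-hydroxystilbene, then oxidative cyclisation (PdCl2(MeCN)2/benzoquinone or PhI(OAc)2) and desilylation. This also bypasses the hindered homologation in step 4.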